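Feature: ring A hides a pent-4-enoate. From the ester carbon through quaternary C4 and methine C5 to the C10=C1 double bond runs the array O2C–C4–C5–C10=C1, which is what a [3,3] shift of an allyl ester enolate leaves behind.
Key disconnection: C4–C5. Putting the allylic oxygen back on C1, which C2–C3 already links to C4, gives a 3-methyl-6-(cyclohexenyl) δ-lactone whose silyl ketene acetal rearranges to ring A (Ireland–Claisen).
Other disconnections: oxirane oxygen (Sharpless epoxidation); C13–CH3 and C14–C15 (methylalumination and hydroxymethylation of a C13≡C14 alkyne grown from a C9 allyl group); C10–C1 (Shapiro vinyllithium plus a Weinreb amide from 2-methylglutaric anhydride); C8–CH3 and C9–C11 (asymmetric conjugate methylation and allylation of 2-methylcyclohexenone).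
Ring order: ring B is bought, the temporary δ-lactone is closed after the fragment union, ring A takes its place in the rearrangement, and the oxirane is made last.
Key step: step 8

Numbering: halimane numbering is used for atoms (decalin C1–C10, side chain C11–C15). β is the face of the C9 side chain and α the face of the C8 and C9 methyl groups.
Assumption: the (R,S,S) antipode of the phosphoramidite is assigned to the (8R) series by analogy with conjugate additions to cyclohexenone. Both antipodes are sold, so the sense would be checked on the allylated ketone and the ligand exchanged if needed.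

Step 1
Reactants: 1 2-methylcyclohex-2-en-1-one; 2 allyl bromide
Product: 5 (2S,3R)-2-allyl-2,3-dimethylcyclohexan-1-one, via dimethylaluminium enolate 3 (not isolated), via lithium aluminate enolate 4 (not isolated)
Conditions: AlMe3 (1.4 equiv), Cu(O2C-C4H3S) (copper thiophene-2-carboxylate, 2 mol %), phosphoramidite from (R)-BINOL and bis[(S)-1-phenylethyl]amine (4 mol %), Et2O, −30 °C; MeLi (1.4 equiv), THF–DMPU, −30 °C; 2 (3 equiv), −30 °C → rt; cold 1 M HCl
Reagents that add atoms: trimethylaluminium, C[Al](C)C
Why: Copper-catalysed asymmetric conjugate addition sets C8 under ligand control, and the regiodefined enolate, made nucleophilic as its aluminate, is allylated at C9 by axial attack anti to the pseudoaxial C8 methyl group, which leaves the two methyl groups cis (tandem conjugate addition–enolate alkylation).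

Step 2
Reactants: 5 (2S,3R)-2-allyl-2,3-dimethylcyclohexan-1-one
Product: 6 N'-[(1E,2S,3R)-2-allyl-2,3-dimethylcyclohexylidene]-2,4,6-triisopropylbenzenesulfonohydrazide
Conditions: 2,4,6-(iPr)3C6H2SO2NHNH2 (1.1 equiv), conc. HCl (cat.), MeCN, rt
Reagents that add atoms: 2,4,6-triisopropylbenzenesulfonyl hydrazide, CC(C)c1cc(C(C)C)c(c(C(C)C)c1)S(=O)(=O)NN
Why: Acid-catalysed hydrazone condensation works on α-quaternary cyclohexanones, touches no stereocentre, and should place the sulfonamide nitrogen on the C5 side away from quaternary C9, which is the geometry used by the later syn deprotonation.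

Step 3
Reactants: 7 2-methylglutaric anhydride (racemic)
Product: 8 5-[methoxy(methyl)amino]-2-methyl-5-oxopentanoic acid (racemic)
Conditions: MeONHMe·HCl (1.05 equiv), Et3N (2.2 equiv), CH2Cl2, 0 °C → rt; 1 M HCl; chromatography
Reagents that add atoms: N,O-dimethylhydroxylamine hydrochloride, CNOC.Cl
Why: In this aminolysis of a cyclic anhydride the secondary amine should prefer the carbonyl next to CH2 over the one next to CHMe, the minor regioisomer is removed at this cheap stage, and the racemic C4 centre does not matter because it is enolised in step 8.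

Step 4
Reactants: 6 trisyl hydrazone of step 2; 8 5-[methoxy(methyl)amino]-2-methyl-5-oxopentanoic acid
Product: 11 5-[(5R,6S)-6-allyl-5,6-dimethylcyclohex-1-en-1-yl]-2-methyl-5-oxopentanoic acid (both C4 epimers), via lithium carboxylate 9 (not isolated), via vinyllithium 10 (not isolated)
Conditions: 6, n-BuLi (2.1 equiv), THF–TMEDA, −78 → 0 °C, recool to −78 °C; add 9 (from 8, n-BuLi 1.0 equiv, THF, −78 °C; 1.2 equiv); −78 → 0 °C; 1 M HCl
Reagents that add atoms: none
Why: In the Shapiro reaction the hydrazone can lose a carbon-bound proton only at C5 because C9 is quaternary, so loss of sulfinate and N2 gives a single C10 vinyllithium, which adds to the Weinreb amide (ketone synthesis without over-addition) far faster than to the carboxylate that masks the acid.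

Step 5
Reactants: 11 keto acid of step 4
Product: 12 methyl 5-[(5R,6S)-6-allyl-5,6-dimethylcyclohex-1-en-1-yl]-2-methyl-5-oxopentanoate (both C4 epimers)
Conditions: MeI (1.5 equiv), K2CO3 (1.5 equiv), DMF, rt
Reagents that add atoms: iodomethane, CI
Why: Carboxylate O-alkylation (SN2 on MeI) masks the acid, which would otherwise consume the borane of the next step, and touches neither the enone nor the stereocentres.

Step 6
Reactants: 12 keto ester of step 5
Product: 13 methyl (5R)-5-[(5R,6S)-6-allyl-5,6-dimethylcyclohex-1-en-1-yl]-5-hydroxy-2-methylpentanoate (both C4 epimers)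
Conditions: (S)-2-methyl-CBS-oxazaborolidine (20 mol %), catecholborane (2 equiv), toluene, −78 → −40 °C; MeOH, then aqueous pH 9 buffer
Reagents that add atoms: none
Why: In the Corey–Bakshi–Shibata reduction the α-branched cyclohexenyl group is the large substituent and the CH2 chain the small one, so the (S)-oxazaborolidine should deliver hydride to the face that gives the (R)-carbinol at C1, and catecholborane is chosen because, unlike BH3, it leaves the terminal alkene and the ester alone at low temperature.

Step 7
Reactants: 13 hydroxy ester of step 6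
Product: 14 (6R)-6-[(5R,6S)-6-allyl-5,6-dimethylcyclohex-1-en-1-yl]-3-methyloxan-2-one (both C4 epimers)
Conditions: PPTS (10 mol %), 4 Å MS, toluene, 80 °C
Reagents that add atoms: none
Why: Acid-catalysed transesterification closes the six-membered lactone by acyl substitution, so the C1–O bond and the C1 configuration are untouched, and the weak acid should not ionise an allylic alcohol whose cation would have only secondary termini.

Step 8
Reactants: 14 δ-lactone of step 7
Product: 17 (1S,5S,6R,8aR)-5-allyl-1,5,6-trimethyl-1,2,3,5,6,7,8,8a-octahydronaphthalene-1-carboxylic acid, via silyl ketene acetal 15 (not isolated), via trimethylsilyl ester 16 (not isolated)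
Conditions: LDA (1.5 equiv), Me3SiCl/Et3N (1:1, 4 equiv, present from the start), THF, −78 °C → rt; solvent change to toluene, 110 °C; 1 M HCl, THF, rt
Reagents that add atoms: none
Why: Deprotonation at C4 in the presence of Me3SiCl gives cyclic ketene acetal 15, and on heating its C4=C(OSi)–O unit and the C1–C10=C5 allyl unit undergo a concerted suprafacial [3,3] shift in which C4–C5 forms as C1–O breaks, which leaves the double bond at C1=C10 and the carboxyl, as silyl ester 16, on C4. The closest known reaction type is the Ireland–Claisen rearrangement of silyl ketene acetals of 6-alkenyl δ-lactones to cyclohexenecarboxylic acids, applied here to a more crowded quaternary-to-tertiary junction. Ring A closes as a six-membered carbocycle, formally 6-endo at the C5=C10 bond, through a boat-shaped array, since only the boat lets the C2–C3 bridge end up cis to C5 on the new alkene. C5 is governed by the (R)-carbinol C1: bond breaking and bond making must share one face of the C10=C5 π bond, and with C2 turned toward C5 the C1–O bond points to the β face, so C4 arrives β and H5 ends α. C4 is governed by two ring-locked geometries, the ketene acetal held by the lactone and the alkene held by ring B, which in the boat stack the C4 methyl above C6 and C3 above H5 and thus give the methyl cis to H5 and the carboxyl β. The selectivity needed is bonding on the β face of C5 (the side of the C9 allyl group, opposite both methyl groups), and the tether secures it because the α-face path from this carbinol would demand a trans double bond in ring A, while the ring B half-chair with the C9 methyl pseudoaxial on the α side keeps the β face open for the small Me3SiO group that must sit over C9.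

Step 9
Reactants: 17 bicyclic acid of step 8
Product: 18 methyl (1S,5S,6R,8aR)-5-allyl-1,5,6-trimethyl-1,2,3,5,6,7,8,8a-octahydronaphthalene-1-carboxylate
Conditions: Me3SiCHN2 (2 M in hexanes, 1.5 equiv), toluene–MeOH 4:1, 0 °C → rt
Reagents that add atoms: trimethylsilyldiazomethane, C[Si](C)(C)C=[N+]=[N-]
Why: Esterification with trimethylsilyldiazomethane alkylates the carboxylate oxygen and therefore is not slowed by the hindrance of the axial carboxyl on quaternary C4.

Step 10
Reactants: 18 bicyclic methyl ester of step 9
Product: 20 methyl (1S,5S,6R,8aR)-5-(3-hydroxypropyl)-1,5,6-trimethyl-1,2,3,5,6,7,8,8a-octahydronaphthalene-1-carboxylate, via B-alkyl-9-BBN adduct 19 (not isolated)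
Conditions: 9-BBN (0.5 M in THF, 1.3 equiv), 0 °C → rt; 3 M NaOH, 30% H2O2, 0 °C → rt
Reagents that add atoms: hydrogen peroxide, OO
Why: In this hydroboration–oxidation the bulky 9-BBN adds anti-Markovnikov to the monosubstituted alkene and ignores the hindered trisubstituted C1=C10 bond, and the hindered ester survives the brief alkaline peroxide treatment.

Step 11
Reactants: 20 primary alcohol of step 10
Product: 21 methyl (1S,5S,6R,8aR)-1,5,6-trimethyl-5-(3-oxopropyl)-1,2,3,5,6,7,8,8a-octahydronaphthalene-1-carboxylate
Conditions: TEMPO (10 mol %), PhI(OAc)2 (1.1 equiv), CH2Cl2, rt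
Reagents that add atoms: none
Why: Oxoammonium (TEMPO) oxidation stops at the aldehyde in the absence of water and leaves the alkene and the ester alone.

Step 12
Reactants: 21 aldehyde of step 11
Product: 22 methyl (1S,5S,6R,8aR)-5-(but-3-yn-1-yl)-1,5,6-trimethyl-1,2,3,5,6,7,8,8a-octahydronaphthalene-1-carboxylate
Conditions: dimethyl (1-diazo-2-oxopropyl)phosphonate (1.5 equiv), K2CO3 (2 equiv), MeOH, 0 °C → rt
Reagents that add atoms: dimethyl (1-diazo-2-oxopropyl)phosphonate, COP(=O)(OC)C(=[N+]=[N-])C(C)=O
Why: The Ohira–Bestmann variant of the Seyferth–Gilbert homologation turns aldehyde carbon C13 into the internal alkyne carbon and brings in C14 under mild carbonate conditions in which methanolysis of the methyl ester is degenerate.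

Step 13
Reactants: 22 terminal alkyne of step 12
Product: 25 methyl (1S,5S,6R,8aR)-5-[(3E)-5-hydroxy-3-methylpent-3-en-1-yl]-1,5,6-trimethyl-1,2,3,5,6,7,8,8a-octahydronaphthalene-1-carboxylate, via alkenyldimethylalane 23 (not isolated), via lithium alkenylalanate 24 (not isolated)
Conditions: AlMe3 (3 equiv), Cp2ZrCl2 (25 mol %), CH2Cl2, 0 °C → rt; volatiles off; hexane–THF, n-BuLi (1 equiv per remaining Al), −78 → 0 °C; (CH2O)n (5 equiv), rt; cold 1 M HCl
Reagents that add atoms: trimethylaluminium, C[Al](C)C; paraformaldehyde (as formaldehyde), C=O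
Why: Zirconocene-catalysed syn methylalumination (Negishi carboalumination) places the methyl on C13 and aluminium on terminal C14, which fixes the E geometry, and the derived alanate is hydroxymethylated with retention by formaldehyde while the ring alkene and the hindered C4 ester, tied up by an extra equivalent of AlMe3, stay inert.

Step 14
Reactants: 25 E allylic alcohol of step 13
Product: 26 methyl (1S,5S,6R,8aR)-5-{2-[(2R,3R)-3-(hydroxymethyl)-2-methyloxiran-2-yl]ethyl}-1,5,6-trimethyl-1,2,3,5,6,7,8,8a-octahydronaphthalene-1-carboxylate (CNP0324371.2)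
Conditions: Ti(OiPr)4 (10 mol %), D-(−)-diethyl tartrate (12 mol %), t-BuOOH (5.5 M in decane, 2 equiv), 4 Å MS, CH2Cl2, −20 °C
Reagents that add atoms: tert-butyl hydroperoxide, CC(C)(C)OO
Why: Sharpless asymmetric epoxidation is directed by the allylic hydroxyl, so the isolated C1=C10 alkene is not touched, and with D-(−)-diethyl tartrate the E trisubstituted allylic alcohol should receive oxygen on the face that gives the (13R,14R)-epoxide, as in the (2R,3R)-epoxidation of geraniol.

Compound list
1 | 2-methylcyclohex-2-en-1-one | CC1=CCCCC1=O | starting material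
2 | allyl bromide | C=CCBr | starting material
3 | dimethylaluminium (R)-2,3-dimethylcyclohex-1-en-1-olate | C[Al](C)OC1=C(C)[C@H](C)CCC1 | intermediate
4 | lithium trimethyl[(R)-2,3-dimethylcyclohex-1-en-1-olato]aluminate | [Li+].C[Al-](C)(C)OC1=C(C)[C@H](C)CCC1 | intermediate
5 | (2S,3R)-2-allyl-2,3-dimethylcyclohexan-1-one (methyl groups cis) | O=C1CCC[C@@H](C)[C@]1(C)CC=C | intermediate
6 | N'-[(1E,2S,3R)-2-allyl-2,3-dimethylcyclohexylidene]-2,4,6-triisopropylbenzenesulfonohydrazide | CC(C)c1cc(C(C)C)c(c(C(C)C)c1)S(=O)(=O)N/N=C1\CCC[C@@H](C)[C@]1(C)CC=C | intermediate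
7 | 2-methylglutaric anhydride (racemic) | CC1CCC(=O)OC1=O | starting material
8 | 5-[methoxy(methyl)amino]-2-methyl-5-oxopentanoic acid (racemic) | CON(C)C(=O)CCC(C)C(=O)O | intermediate
9 | lithium 5-[methoxy(methyl)amino]-2-methyl-5-oxopentanoate | [Li+].CON(C)C(=O)CCC(C)C([O-])=O | intermediate
10 | [(5R,6S)-6-allyl-5,6-dimethylcyclohex-1-en-1-yl]lithium | [Li]C1=CCC[C@@H](C)[C@]1(C)CC=C | intermediate
11 | 5-[(5R,6S)-6-allyl-5,6-dimethylcyclohex-1-en-1-yl]-2-methyl-5-oxopentanoic acid (both C4 epimers) | OC(=O)C(C)CCC(=O)C1=CCC[C@@H](C)[C@]1(C)CC=C | intermediate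
12 | methyl 5-[(5R,6S)-6-allyl-5,6-dimethylcyclohex-1-en-1-yl]-2-methyl-5-oxopentanoate (both C4 epimers) | COC(=O)C(C)CCC(=O)C1=CCC[C@@H](C)[C@]1(C)CC=C | intermediate
13 | methyl (5R)-5-[(5R,6S)-6-allyl-5,6-dimethylcyclohex-1-en-1-yl]-5-hydroxy-2-methylpentanoate (both C4 epimers) | COC(=O)C(C)CC[C@@H](O)C1=CCC[C@@H](C)[C@]1(C)CC=C | intermediate
14 | (6R)-6-[(5R,6S)-6-allyl-5,6-dimethylcyclohex-1-en-1-yl]-3-methyloxan-2-one (both C4 epimers) | CC1CC[C@@H](OC1=O)C1=CCC[C@@H](C)[C@]1(C)CC=C | intermediate
15 | {[(2R)-2-[(5R,6S)-6-allyl-5,6-dimethylcyclohex-1-en-1-yl]-5-methyl-3,4-dihydro-2H-pyran-6-yl]oxy}trimethylsilane | C[Si](C)(C)OC1=C(C)CC[C@@H](O1)C1=CCC[C@@H](C)[C@]1(C)CC=C | intermediate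
16 | trimethylsilyl (1S,5S,6R,8aR)-5-allyl-1,5,6-trimethyl-1,2,3,5,6,7,8,8a-octahydronaphthalene-1-carboxylate | C[Si](C)(C)OC(=O)[C@@]1(C)CCC=C2[C@H]1CC[C@@H](C)[C@]2(C)CC=C | intermediate
17 | (1S,5S,6R,8aR)-5-allyl-1,5,6-trimethyl-1,2,3,5,6,7,8,8a-octahydronaphthalene-1-carboxylic acid | OC(=O)[C@@]1(C)CCC=C2[C@H]1CC[C@@H](C)[C@]2(C)CC=C | intermediate
18 | methyl (1S,5S,6R,8aR)-5-allyl-1,5,6-trimethyl-1,2,3,5,6,7,8,8a-octahydronaphthalene-1-carboxylate | COC(=O)[C@@]1(C)CCC=C2[C@H]1CC[C@@H](C)[C@]2(C)CC=C | intermediate
19 | 9-BBN adduct of 18 (boron on C13) | COC(=O)[C@@]1(C)CCC=C2[C@H]1CC[C@@H](C)[C@]2(C)CCCB1C2CCCC1CCC2 | intermediate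
20 | methyl (1S,5S,6R,8aR)-5-(3-hydroxypropyl)-1,5,6-trimethyl-1,2,3,5,6,7,8,8a-octahydronaphthalene-1-carboxylate | COC(=O)[C@@]1(C)CCC=C2[C@H]1CC[C@@H](C)[C@]2(C)CCCO | intermediate
21 | methyl (1S,5S,6R,8aR)-1,5,6-trimethyl-5-(3-oxopropyl)-1,2,3,5,6,7,8,8a-octahydronaphthalene-1-carboxylate | COC(=O)[C@@]1(C)CCC=C2[C@H]1CC[C@@H](C)[C@]2(C)CCC=O | intermediate
22 | methyl (1S,5S,6R,8aR)-5-(but-3-yn-1-yl)-1,5,6-trimethyl-1,2,3,5,6,7,8,8a-octahydronaphthalene-1-carboxylate | COC(=O)[C@@]1(C)CCC=C2[C@H]1CC[C@@H](C)[C@]2(C)CCC#C | intermediate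
23 | (E)-alkenyldimethylalane from 22 (methyl on C13, AlMe2 on C14) | COC(=O)[C@@]1(C)CCC=C2[C@H]1CC[C@@H](C)[C@]2(C)CC/C(C)=C/[Al](C)C | intermediate
24 | lithium butyl(dimethyl)alkenylalanate from 23 | [Li+].COC(=O)[C@@]1(C)CCC=C2[C@H]1CC[C@@H](C)[C@]2(C)CC/C(C)=C/[Al-](C)(C)CCCC | intermediate
25 | methyl (1S,5S,6R,8aR)-5-[(3E)-5-hydroxy-3-methylpent-3-en-1-yl]-1,5,6-trimethyl-1,2,3,5,6,7,8,8a-octahydronaphthalene-1-carboxylate | COC(=O)[C@@]1(C)CCC=C2[C@H]1CC[C@@H](C)[C@]2(C)CC/C(C)=C/CO | intermediate
26 | methyl (1S,5S,6R,8aR)-5-{2-[(2R,3R)-3-(hydroxymethyl)-2-methyloxiran-2-yl]ethyl}-1,5,6-trimethyl-1,2,3,5,6,7,8,8a-octahydronaphthalene-1-carboxylate | COC(=O)[C@@]1(C)CCC=C2[C@H]1CC[C@@H](C)[C@]2(C)CC[C@@]1(C)O[C@@H]1CO | target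

Total step count: 14. Longest linear sequence: 13 (steps 1, 2 and 4–14). Step 3 lies on the short branch.

Steps most likely to fail

Step 8. The rearrangement may stall. The enforced boat holds the silyloxy group over quaternary C9 and has to join a quaternary to a tertiary carbon, so thermal elimination across C1–O, C-silylation or hydrolysis of the ketene acetal could outrun C4–C5 bond formation. The fallback divides the work of the step among three known reactions: an acyclic Ireland–Claisen that is free to adopt a chair makes C4–C5, ring-closing metathesis closes ring A, and the C4 methyl is added last. It sets out from hydrazone 6. The Shapiro reaction to vinyllithium 10 and a quench with paraformaldehyde should give [(5R,6S)-6-allyl-5,6-dimethylcyclohex-1-en-1-yl]methanol F1. Esterification with hex-5-enoic acid (EDC·HCl, DMAP, CH2Cl2) gives its hex-5-enoate F2. LDA and Me3SiCl, then warming and acidic work-up, should give 2-(3-allyl-3,4-dimethyl-2-methylidenecyclohexyl)hex-5-enoic acid F3 by bonding on the β face, opposite the pseudoaxial C9 methyl. Me3SiCHN2 gives its methyl ester F4. The second-generation Grubbs catalyst in dilute toluene joins C1 to C10 with loss of ethene to give the 4-demethyl bicyclic ester F5; the six-membered closure should outpace the nine-membered one through the C9 allyl group. LDA and then MeI should alkylate the exocyclic ester enolate from the equatorial α side. The sequence comes back to the route at 18.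

Step 4. The hindered vinyllithium may act as a base toward the C2 methylene of the amide, or the sparingly soluble carboxylate may react too slowly, so protonation of the organolithium would compete with acylation. The fallback replaces the acylation by a chromium-mediated addition to an aldehyde. It sets out from ketone 5 and acid 8. KHMDS and PhNTf2 convert 5 into (5R,6S)-6-allyl-5,6-dimethylcyclohex-1-en-1-yl trifluoromethanesulfonate F6. MeI and K2CO3 convert 8 into methyl 5-[methoxy(methyl)amino]-2-methyl-5-oxopentanoate F7, whose amide is reduced selectively by Cp2Zr(H)Cl in THF to methyl 2-methyl-5-oxopentanoate F8. Nozaki–Hiyama–Kishi coupling of the two (CrCl2, catalytic NiCl2, DMF, rt) tolerates the ester and the terminal alkene and should give the C1-epimeric allylic alcohol methyl 5-(6-allyl-5,6-dimethylcyclohexenyl)-5-hydroxy-2-methylpentanoate F9. Oxidation with Dess–Martin periodinane comes back to the route at 12.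

Step 6. Facial selectivity may be poor. The enone is twisted by the neighbouring quaternary C9, and the resident stereocentres may oppose the catalyst, and any erosion at C1 is passed on to C4 and C5 in step 8. The fallback sets C1 by an invertive C–O bond formation instead of by the reduction alone. It sets out from 12. The antipodal (R)-2-methyl-CBS-oxazaborolidine with catecholborane, then the matched pair, should give methyl (5S)-5-[(5R,6S)-6-allyl-5,6-dimethylcyclohex-1-en-1-yl]-5-hydroxy-2-methylpentanoate F10. LiOH in THF–water gives the (5S)-hydroxy acid F11. Mitsunobu lactonisation (PPh3, DIAD, toluene, high dilution) activates the alcohol, so the carboxylate displaces it with inversion at C1. The sequence comes back to the route at 14.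

Further compounds
F1 | step 8 | [(5R,6S)-6-allyl-5,6-dimethylcyclohex-1-en-1-yl]methanol | OCC1=CCC[C@@H](C)[C@]1(C)CC=C
F2 | step 8 | [(5R,6S)-6-allyl-5,6-dimethylcyclohex-1-en-1-yl]methyl hex-5-enoate | C=CCCCC(=O)OCC1=CCC[C@@H](C)[C@]1(C)CC=C
F3 | step 8 | 2-(3-allyl-3,4-dimethyl-2-methylidenecyclohexyl)hex-5-enoic acid (C5, C8, C9 as in 18; both C4 epimers) | OC(=O)C(CCC=C)[C@@H]1CC[C@@H](C)[C@](C)(CC=C)C1=C
F4 | step 8 | methyl ester of F3 | COC(=O)C(CCC=C)[C@@H]1CC[C@@H](C)[C@](C)(CC=C)C1=C
F5 | step 8 | methyl 5-allyl-5,6-dimethyl-1,2,3,5,6,7,8,8a-octahydronaphthalene-1-carboxylate (C5, C8, C9 as in 18; both C4 epimers) | COC(=O)C1CCC=C2[C@H]1CC[C@@H](C)[C@]2(C)CC=C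
F6 | step 4 | (5R,6S)-6-allyl-5,6-dimethylcyclohex-1-en-1-yl trifluoromethanesulfonate | FC(F)(F)S(=O)(=O)OC1=CCC[C@@H](C)[C@]1(C)CC=C
F7 | step 4 | methyl 5-[methoxy(methyl)amino]-2-methyl-5-oxopentanoate | CON(C)C(=O)CCC(C)C(=O)OC
F8 | step 4 | methyl 2-methyl-5-oxopentanoate | COC(=O)C(C)CCC=O
F9 | step 4 | methyl 5-[(5R,6S)-6-allyl-5,6-dimethylcyclohex-1-en-1-yl]-5-hydroxy-2-methylpentanoate (C1 epimers) | COC(=O)C(C)CCC(O)C1=CCC[C@@H](C)[C@]1(C)CC=C
F10 | step 6 | methyl (5S)-5-[(5R,6S)-6-allyl-5,6-dimethylcyclohex-1-en-1-yl]-5-hydroxy-2-methylpentanoate | COC(=O)C(C)CC[C@H](O)C1=CCC[C@@H](C)[C@]1(C)CC=C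
F11 | step 6 | (5S)-5-[(5R,6S)-6-allyl-5,6-dimethylcyclohex-1-en-1-yl]-5-hydroxy-2-methylpentanoic acid | OC(=O)C(C)CC[C@H](O)C1=CCC[C@@H](C)[C@]1(C)CC=C
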